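Slowness is the first suspicion when a run stands far from complete, so the questioning starts there.

| setting | south | north-east | north-west | flask |
|---|---|---|---|---|
| substrate | 0.67 M | 0.67 M | 0.67 M | 0.67 M |
| coupling partner | 1.1 equiv | 1.1 equiv | 1.1 equiv | 1.10 equiv |
| free catalyst | 0.062 mol% | 0.14 mol% | 0.092 mol% | 0.092 mol% |
| impurity | 0.83 mM | 0.83 mM | 1.7 mM | 0.83 mM |
| remark | run made earlier | run made earlier | run made earlier |  |
| time |  |  |  | 5.0 h |

| run | time / h | substrate / % | product / % |
|---|---|---|---|
| south | 0.250 | 81.8 | 19.0 |
| south | 0.833 | 79.9 | 18.5 |
| south | 1.33 | 81.1 | 19.5 |
| south | 2.00 | 80.0 | 19.7 |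
| south | 3.00 | 81.0 | 19.2 |
| south | 4.00 | 79.8 | 19.2 |
| north-east | 0.667 | 23.0 | 76.2 |
| north-east | 1.33 | 2.2 | 97.5 |
| north-east | 2.00 | 0.6 | 100.2 |
| north-east | 2.50 | 0 | 99.7 |
| north-east | 3.00 | 0 | 100.3 |
| north-east | 4.00 | 0.8 | 99.6 |
| north-west | 0.333 | 87.3 | 12.2 |
| north-west | 0.667 | 86.9 | 13.7 |
| north-west | 1.00 | 86.7 | 13.5 |
| north-west | 2.00 | 87.4 | 13.0 |
| north-west | 4.00 | 86.5 | 12.9 |

(each reading ± 0.5 percentage points)

- steps thought possible: substrate + free catalyst -> catalyst intermediate A; coupling partner + catalyst intermediate A -> catalyst intermediate B; catalyst intermediate B -> by-product + catalyst intermediate C; catalyst intermediate C <-> catalyst intermediate D; catalyst intermediate D <-> free catalyst + product; free catalyst + impurity -> spent catalyst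

* how much of the substrate has reacted by 5.0 h
* how much product there is at 5.0 h, in percent of the substrate charged
* amount of product if the flask were left three thousand times as long, in percent of the substrate charged

Is the south run slow? No, it has stopped: its product reads 19.0% at 0.250 h and 19.2% at 4.00 h, a change within the scatter of 0.5 percentage points.

What stopped it? The south run charged 0.415 mM of free catalyst against 0.83 mM of impurity, and it stalled. The north-west run charged 0.616 mM against 1.7 mM, and it stalled too. The north-east run charged 0.938 mM, more than its 0.83 mM of impurity, and it reached 99.6% product. So I read these runs as impurity capturing catalyst one for one.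

How far does a dying catalyst get? Free catalyst has two exits: substrate takes it into the working round, and impurity turns it into spent catalyst. Both rates are proportional to c(free catalyst), so in their ratio it cancels. The fractional loss of substrate is then a constant times the fractional loss of impurity. With less catalyst than impurity, and with the catalyst ending as spent catalyst, c(impurity) ends lowered by the catalyst charge, which gives:

ln(substrate charged / substrate left) = factor × ln[c(impurity) at start / (c(impurity) at start − c(free catalyst) at start)]

The south plateau averages 80.6% substrate, which reads the factor, the rate constant of entry over that of capture, the selectivity factor, as 0.311.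

But one run can yield any constant; does it survive a second? The north-west plateau, from different charges, averages 87.0% and reads 0.310.

And the flask? Its 0.616 mM of free catalyst is less than its 0.83 mM of impurity, so I expect a stall at 34.4% reacted. The earlier plateaus stay flat and substrate plus product stays near the charge, so I give the same figure for product and for the long wait.

The forecast gave 34.5% reacted, 34.3% product and 34.5% after the long wait, holding that “waiting longer gains nothing”.

The flask gives 34.1% reacted, 34.1% product and 34.1% after the long wait.

    substrate + free catalyst → catalyst intermediate A (k = 24000 M⁻¹ min⁻¹)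
    coupling partner + catalyst intermediate A → catalyst intermediate B (k = 360 M⁻¹ min⁻¹)
    catalyst intermediate B → by-product + catalyst intermediate C (k = 230 min⁻¹)
    catalyst intermediate C ⇌ catalyst intermediate D (K = 0.890, k = 280 min⁻¹)
    catalyst intermediate D ⇌ free catalyst + product (K = 1.50 M, k = 790 min⁻¹)
    free catalyst + impurity → spent catalyst (k = 78000 M⁻¹ min⁻¹)

Capture of free catalyst by impurity is the main reason this flask stops at 34.1%, because the same flask without that step reaches 100%. A neighbouring flask with 0.40 M of substrate, at the same loading and impurity, charges 0.368 mM of free catalyst; the factor 0.311 gives it 16.7% reacted, and that flask reacted 16.5%.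

The readings come from a simulation with made-up constants, and the scatter is random.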